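**Plan**
- Retrosynthesis: the two free hydroxyls are traced back to a 5-O-methyl, 4'-O-benzyl flavone, and ring C of that flavone is then cut at three bonds at once: O1–C8a, C4–C4a and O1–C2.
- Enabling feature: C8a and C4a are neighbouring carbons of ring A that carry O1 and the C4 carbonyl and are flanked by the oxygenated C8 and C5. They are the two carbons of the symmetric 3,4,5,6-tetramethoxybenzyne, which can be inserted into the carboxyl C–O bond of a 2,3-dimethoxyacrylic acid that already holds ring B, the 3-methoxy group and a methoxide leaving group at the future C2.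
- Forward: the ortho-silylaryl triflate comes from 1,2,3,4-tetramethoxybenzene in three steps and the acid from methyl 2,4-dihydroxybenzoate and methyl methoxyacetate in five. The two are joined and ring C, the only ring made, closes in the same flask; BCl3 then frees the 5- and 4'-hydroxyls.
- Stereochemistry: the target has no stereocentre; the only stereo-element on the way, the enol ether geometry, is lost in the ring closure.

Key step: step 9

Assumption: the enol ether ester and the acid derived from it are drawn as the E isomers for definiteness; the other isomer or a mixture would serve equally, because ring closure runs by addition–elimination.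

**Step 1**
Reactants: 1 1,2,3,4-tetramethoxybenzene
Product: 4 2,3,4,5-tetramethoxyphenol, via (2,3,4,5-tetramethoxyphenyl)lithium 2 (not isolated), via lithium aryltrimethoxyborate 3 (not isolated)
Conditions: n-BuLi, TMEDA, THF, 0 °C → rt; B(OMe)3, −78 °C → rt; AcOH, 30% H2O2, 0 °C → rt
Reagents that add atoms: hydrogen peroxide, OO
Why: Directed ortho-lithiation next to a methoxy group (the two free positions are equivalent), borylation and peroxide-induced aryl shift from boron to oxygen make up the standard one-flask hydroxylation of alkoxyarenes.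

**Step 2**
Reactants: 4 2,3,4,5-tetramethoxyphenol
Product: 5 2-bromo-3,4,5,6-tetramethoxyphenol
Conditions: NBS (1.0 equiv), CH2Cl2, −78 → 0 °C
Reagents that add atoms: N-bromosuccinimide, O=C1CCC(=O)N1Br
Why: Electrophilic aromatic bromination can only occur at the single unsubstituted position, ortho to the hydroxyl, and the cold anhydrous medium should hold back oxidation of the electron-rich phenol.

**Step 3**
Reactants: 5 2-bromo-3,4,5,6-tetramethoxyphenol
Product: 8 3,4,5,6-tetramethoxy-2-(trimethylsilyl)phenyl trifluoromethanesulfonate, via aryl trimethylsilyl ether 6 (not isolated), via lithium 2-(trimethylsilyl)phenoxide 7 (not isolated)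
Conditions: (Me3Si)2NH, THF, 70 °C, then evaporation; n-BuLi, THF, −100 → −80 °C; Tf2O, −100 °C → rt
Reagents that add atoms: hexamethyldisilazane, C[Si](C)(C)N[Si](C)(C)C; trifluoromethanesulfonic anhydride, O=S(=O)(OS(=O)(=O)C(F)(F)F)C(F)(F)F
Why: O-silylation, bromine–lithium exchange and 1,3 O→C silyl shift (retro-Brook rearrangement) give the ortho-silyl phenoxide, which is triflated in the same flask, the standard one-pot route to ortho-silylaryl triflates.

**Step 4**
Reactants: 9 methyl 2,4-dihydroxybenzoate
Product: 10 methyl 4-(benzyloxy)-2-hydroxybenzoate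
Conditions: BnBr (1.05 equiv), K2CO3, acetone, reflux
Reagents that add atoms: benzyl bromide, BrCc1ccccc1
Why: Williamson etherification takes place at the 4-hydroxyl because the 2-hydroxyl is held in a hydrogen bond to the ester carbonyl and is much less nucleophilic.

**Step 5**
Reactants: 10 methyl 4-(benzyloxy)-2-hydroxybenzoate
Product: 11 methyl 4-(benzyloxy)-2-methoxybenzoate
Conditions: MeI, K2CO3, DMF, 60 °C
Reagents that add atoms: iodomethane, CI
Why: Williamson methylation of the remaining chelated phenol proceeds under the more forcing conditions of a dipolar aprotic solvent and heat.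

**Step 6**
Reactants: 11 methyl 4-(benzyloxy)-2-methoxybenzoate; 12 methyl methoxyacetate
Product: 13 methyl 3-[4-(benzyloxy)-2-methoxyphenyl]-2-methoxy-3-oxopropanoate (racemic)
Conditions: 12 (1.5 equiv), LiN(SiMe3)2 (3 equiv), THF, −78 → 0 °C; aq. HCl work-up
Reagents that add atoms: none
Why: In this crossed Claisen condensation the non-enolisable benzoate is the acceptor for the lithium enolate of methyl methoxyacetate, and excess amide base drives the equilibrium by deprotonating the β-keto ester formed.

**Step 7**
Reactants: 13 methyl 3-[4-(benzyloxy)-2-methoxyphenyl]-2-methoxy-3-oxopropanoate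
Product: 14 methyl (E)-3-[4-(benzyloxy)-2-methoxyphenyl]-2,3-dimethoxyprop-2-enoate
Conditions: KN(SiMe3)2, THF/DMPU, −78 °C; MeOTf, −78 → 0 °C
Reagents that add atoms: methyl trifluoromethanesulfonate, COS(=O)(=O)C(F)(F)F
Why: O-alkylation of the β-keto ester enolate is favoured by the potassium counter-ion, the dipolar co-solvent and the hard electrophile, and the α-carbon, which already bears a methoxy group, is shielded from C-methylation.

**Step 8**
Reactants: 14 methyl (E)-3-[4-(benzyloxy)-2-methoxyphenyl]-2,3-dimethoxyprop-2-enoate
Product: 15 (E)-3-[4-(benzyloxy)-2-methoxyphenyl]-2,3-dimethoxyprop-2-enoic acid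
Conditions: LiOH·H2O, THF/MeOH/H2O, 50 °C; then 1 M HCl to pH 4, 0 °C
Reagents that add atoms: lithium hydroxide, [Li+].[OH-]
Why: Saponification by acyl–oxygen cleavage frees the acid, the electron-rich β-alkoxy enoate resists conjugate attack by hydroxide, and cold acidification to pH 4 should leave the enol ether intact.

**Step 9**
Reactants: 15 (E)-3-[4-(benzyloxy)-2-methoxyphenyl]-2,3-dimethoxyprop-2-enoic acid; 8 3,4,5,6-tetramethoxy-2-(trimethylsilyl)phenyl trifluoromethanesulfonate
Product: 18 4'-(benzyloxy)-3,5,6,7,8,2'-hexamethoxyflavone, via 3,4,5,6-tetramethoxybenzyne 16 (not isolated), via cesium ortho-acylphenoxide 17 (not isolated)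
Conditions: 8 (1.5 equiv), CsF (4 equiv), THF, 125 °C, sealed tube; then dilute aq. HCl
Reagents that add atoms: none
Why: Fluoride removes the silyl group of 8 and triflate leaves to give the symmetric aryne 16, the cesium carboxylate of 15 adds to it through oxygen, and the aryl anion so formed attacks the neighbouring ester carbonyl through a four-membered alkoxide that opens to the ortho-acylphenoxide 17, so that O1–C8a and C4–C4a arise by net insertion of the aryne into the carboxyl C–O bond. The closest known reaction type is the CsF-mediated insertion of arynes into carboxylic acids, which gives ortho-hydroxyaryl ketones and, with cinnamic or arylpropiolic acids, chromanones or flavones in the same flask; the β-methoxyacrylic acid and the tetraalkoxybenzyne are new substrates for it. Ring C closes by 6-endo-trig conjugate addition of the phenoxide oxygen to the β-carbon of the β-methoxy enone (O1–C2), and loss of methoxide from the resulting enolate (addition–elimination) makes the closure irreversible and gives the 3-methoxypyranone directly. No stereocentre is formed, and the alkene geometry of 15 is lost in the enolate that precedes elimination. No regioselectivity is required because the two aryne carbons are equivalent, each flanked by a methoxy group; the selectivity that is required is acyl transfer in preference to protonation of the aryl anion, which the aprotic medium, the excess of CsF, the high temperature and the proximity of the ester carbonyl favour. Any ortho-hydroxyaryl enone that escapes cyclisation should close during the acidic work-up.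

**Step 10**
Reactants: 18 4'-(benzyloxy)-3,5,6,7,8,2'-hexamethoxyflavone
Product: 19 5,4'-dihydroxy-3,6,7,8,2'-pentamethoxyflavone
Conditions: BCl3 (4 equiv), pentamethylbenzene (3 equiv), CH2Cl2, −78 → 0 °C; then MeOH, dilute aq. HCl
Reagents that add atoms: none
Why: BCl3 is held between the C4 carbonyl and O5 in a six-membered chelate and cleaves only that peri methyl ether (chelation-controlled demethylation), and it also ionises the benzyl ether, whose cation is trapped by pentamethylbenzene, while the unchelated methyl ethers should survive at or below 0 °C.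

**Compound list**
1 | 1,2,3,4-tetramethoxybenzene | COc1ccc(OC)c(OC)c1OC | starting material
2 | (2,3,4,5-tetramethoxyphenyl)lithium | [Li]c1cc(OC)c(OC)c(OC)c1OC | intermediate (not isolated)
3 | lithium trimethoxy(2,3,4,5-tetramethoxyphenyl)borate | [Li+].CO[B-](OC)(OC)c1cc(OC)c(OC)c(OC)c1OC | intermediate (not isolated)
4 | 2,3,4,5-tetramethoxyphenol | COc1cc(O)c(OC)c(OC)c1OC | intermediate
5 | 2-bromo-3,4,5,6-tetramethoxyphenol | COc1c(Br)c(O)c(OC)c(OC)c1OC | intermediate
6 | (2-bromo-3,4,5,6-tetramethoxyphenoxy)trimethylsilane | COc1c(Br)c(O[Si](C)(C)C)c(OC)c(OC)c1OC | intermediate (not isolated)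
7 | lithium 3,4,5,6-tetramethoxy-2-(trimethylsilyl)phenolate | [Li+].COc1c([Si](C)(C)C)c([O-])c(OC)c(OC)c1OC | intermediate (not isolated)
8 | 3,4,5,6-tetramethoxy-2-(trimethylsilyl)phenyl trifluoromethanesulfonate | COc1c(OC)c(OC)c(OC)c(OS(=O)(=O)C(F)(F)F)c1[Si](C)(C)C | intermediate
9 | methyl 2,4-dihydroxybenzoate | COC(=O)c1ccc(O)cc1O | starting material
10 | methyl 4-(benzyloxy)-2-hydroxybenzoate | COC(=O)c1ccc(OCc2ccccc2)cc1O | intermediate
11 | methyl 4-(benzyloxy)-2-methoxybenzoate | COC(=O)c1ccc(OCc2ccccc2)cc1OC | intermediate
12 | methyl methoxyacetate | COCC(=O)OC | starting material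
13 | methyl 3-[4-(benzyloxy)-2-methoxyphenyl]-2-methoxy-3-oxopropanoate (racemic) | COC(=O)C(OC)C(=O)c1ccc(OCc2ccccc2)cc1OC | intermediate
14 | methyl (E)-3-[4-(benzyloxy)-2-methoxyphenyl]-2,3-dimethoxyprop-2-enoate | CO/C(c1ccc(OCc2ccccc2)cc1OC)=C(/OC)C(=O)OC | intermediate
15 | (E)-3-[4-(benzyloxy)-2-methoxyphenyl]-2,3-dimethoxyprop-2-enoic acid | CO/C(c1ccc(OCc2ccccc2)cc1OC)=C(/OC)C(=O)O | intermediate
16 | 3,4,5,6-tetramethoxybenzyne | COC1=C(OC)C(OC)=C(OC)C#C1 | intermediate (not isolated)
17 | cesium 2-{(E)-3-[4-(benzyloxy)-2-methoxyphenyl]-2,3-dimethoxyprop-2-enoyl}-3,4,5,6-tetramethoxyphenolate | [Cs+].CO/C(c1ccc(OCc2ccccc2)cc1OC)=C(/OC)C(=O)c1c([O-])c(OC)c(OC)c(OC)c1OC | intermediate (not isolated)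
18 | 4'-(benzyloxy)-3,5,6,7,8,2'-hexamethoxyflavone | COc1cc(OCc2ccccc2)ccc1-c1oc2c(OC)c(OC)c(OC)c(OC)c2c(=O)c1OC | intermediate
19 | 5,4'-dihydroxy-3,6,7,8,2'-pentamethoxyflavone | COc1cc(O)ccc1-c1oc2c(OC)c(OC)c(OC)c(O)c2c(=O)c1OC | target

**Step count**
Total: 10 steps. Longest linear sequence: 7 steps (steps 4 to 10, from methyl 2,4-dihydroxybenzoate).

**Steps most likely to fail**

Step 9. The aryl anion formed after addition of the carboxylate may be protonated before it reaches the ester carbonyl, leaving the simple O-aryl ester, or the aryne may be consumed by the methoxide that the ring closure expels. The fallback builds ring C by a Baker–Venkataraman sequence; it sets out from phenol 4 and ester 11 and comes back at flavone 18. Phenol 4 would be acylated at its only free ring position with methoxyacetyl chloride and BF3·OEt2 (O-acylation, then Fries rearrangement) to give 1-(2-hydroxy-3,4,5,6-tetramethoxyphenyl)-2-methoxyethan-1-one F1. Ester 11 would be saponified with LiOH to 4-(benzyloxy)-2-methoxybenzoic acid F2 and converted with oxalyl chloride and catalytic DMF into 4-(benzyloxy)-2-methoxybenzoyl chloride F3. Acylation of F1 with F3 in pyridine with DMAP would give 2-(methoxyacetyl)-3,4,5,6-tetramethoxyphenyl 4-(benzyloxy)-2-methoxybenzoate F4. KOH in pyridine would then shift the aroyl group from oxygen to carbon and give 1-[4-(benzyloxy)-2-methoxyphenyl]-3-(2-hydroxy-3,4,5,6-tetramethoxyphenyl)-2-methoxypropane-1,3-dione F5. Cyclodehydration of F5 with TsOH in toluene at 80 °C would give 18.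

Step 7. Methylation of the enolate at the α-carbon may compete with methylation at oxygen and give a quaternary α-methoxy-α-methyl keto ester. The fallback avoids enolate chemistry; it sets out from keto ester 13 and comes back at enol ether 14. Acid-catalysed acetalisation of the aryl ketone (HC(OMe)3, TsOH, MeOH, 60 °C), helped by the 2,4-dialkoxyphenyl group that stabilises the oxocarbenium ion, would give methyl 3-[4-(benzyloxy)-2-methoxyphenyl]-2,3,3-trimethoxypropanoate F6. Loss of methanol from F6 across C2–C3 (Me3SiOTf, iPr2NEt, CH2Cl2, 0 °C) would give 14, and alkylation at carbon cannot occur on this path.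

Step 2. NBS may oxidise the para-methoxyphenol 4 to a methoxybenzoquinone faster than it brominates the ring. The bromine is needed only as the handle for the silyl shift of step 3, so the fallback replaces halogenation by carbamate-directed ortho-metalation; it sets out from phenol 4 and comes back at triflate 8, passing by steps 2 and 3. Isopropyl isocyanate with catalytic Et3N would give 2,3,4,5-tetramethoxyphenyl N-isopropylcarbamate F7. N-silylation in the flask (Me3SiOTf, TMEDA), lithiation with n-BuLi at −78 °C at the only ring hydrogen and quenching with Me3SiCl would give 3,4,5,6-tetramethoxy-2-(trimethylsilyl)phenyl N-isopropylcarbamate F8. Cleavage of the carbamate with DBU and Et2NH in MeCN, followed by triflation of the freed phenoxide with PhNTf2 in the same flask, would give 8.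

**Further compounds**
F1 | step 9 | 1-(2-hydroxy-3,4,5,6-tetramethoxyphenyl)-2-methoxyethan-1-one | COCC(=O)c1c(O)c(OC)c(OC)c(OC)c1OC
F2 | step 9 | 4-(benzyloxy)-2-methoxybenzoic acid | COc1cc(OCc2ccccc2)ccc1C(=O)O
F3 | step 9 | 4-(benzyloxy)-2-methoxybenzoyl chloride | COc1cc(OCc2ccccc2)ccc1C(Cl)=O
F4 | step 9 | 2-(methoxyacetyl)-3,4,5,6-tetramethoxyphenyl 4-(benzyloxy)-2-methoxybenzoate | COCC(=O)c1c(OC(=O)c2ccc(OCc3ccccc3)cc2OC)c(OC)c(OC)c(OC)c1OC
F5 | step 9 | 1-[4-(benzyloxy)-2-methoxyphenyl]-3-(2-hydroxy-3,4,5,6-tetramethoxyphenyl)-2-methoxypropane-1,3-dione (racemic) | COC(C(=O)c1ccc(OCc2ccccc2)cc1OC)C(=O)c1c(O)c(OC)c(OC)c(OC)c1OC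
F6 | step 7 | methyl 3-[4-(benzyloxy)-2-methoxyphenyl]-2,3,3-trimethoxypropanoate (racemic) | COC(=O)C(OC)C(OC)(OC)c1ccc(OCc2ccccc2)cc1OC
F7 | step 2 | 2,3,4,5-tetramethoxyphenyl N-isopropylcarbamate | CC(C)NC(=O)Oc1cc(OC)c(OC)c(OC)c1OC
F8 | step 2 | 3,4,5,6-tetramethoxy-2-(trimethylsilyl)phenyl N-isopropylcarbamate | CC(C)NC(=O)Oc1c([Si](C)(C)C)c(OC)c(OC)c(OC)c1OC
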